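**Assumptions**
- (S)-But-3-en-2-ol (3) and 3-(TBSO)propanoic acid (6) are treated as commercial; 6 is otherwise one silylation plus saponification from methyl 3-hydroxypropanoate.
- C2 of the target is not set by a dedicated reaction. It is set in the last step by reversible benzylic ionisation, with C3 controlling the outcome, and the all-trans (2,3-trans, 3,4-trans) THF is assumed to dominate.
- TBS = tert-butyldimethylsilyl; Ar = 4-(TBSO)-3,5-dimethoxyphenyl.

**Retrosynthetic overview**
1. The only non-aryl ring, the THF, is closed last: the primary C5–OH captures the syringyl benzylic cation or quinone methide at C2, and C3 steers C2 to the 2,3-trans isomer.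
2. The open-chain tetraol-ketone comes from two aryl Grignard additions, to a Weinreb amide (giving the C7' ketone) and to an aldehyde (giving the C2 carbinol).
3. The aldehyde is the ozonolysis product of the propenyl group, which is the traceless remnant of the chiral carbinol of (S)-but-3-en-2-ol.
4. The key step is an Ireland–Claisen [3,3] rearrangement that forms the C3–C4 bond (C8–C8'). It sets C3 and C4 from the (S)-carbinol through a chair transition state.
5. The allylic alcohol comes from cross-metathesis of (S)-but-3-en-2-ol with allyl TBS ether; the acid partner is 3-(TBSO)propanoic acid.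

---

**Step 1**
Reactants: 1 (4-bromo-2,6-dimethoxyphenol)
Product: 2 (tert-butyl(4-bromo-2,6-dimethoxyphenoxy)dimethylsilane)
Conditions: TBSCl, imidazole, DMF, rt
Reagents that add atoms: TBSCl, C[Si](C)(C)C(C)(C)Cl
Why: Silylation of the phenol makes a protected aryl bromide that tolerates Grignard formation and later additions (silyl ether protection).

**Step 2**
Reactants: 3 ((S)-but-3-en-2-ol), 4 (allyl TBS ether, 3 equiv)
Product: 5 ((S,E)-5-(TBSO)pent-3-en-2-ol)
Conditions: Hoveyda–Grubbs II (5 mol%), CH2Cl2, 40 °C
Reagents that add atoms: none (ethylene is lost)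
Why: Cross-metathesis gives the E-alkene with the carbinol untouched, so the chirality is carried into the Claisen step.

**Step 3**
Reactants: 5, 6 (3-(TBSO)propanoic acid)
Product: 7 (allylic ester of 5 with 6)
Conditions: EDC·HCl, cat. DMAP, CH2Cl2, 0 °C to rt
Reagents that add atoms: none
Why: Steglich esterification of the secondary allylic alcohol does not touch the stereocentre.

**Step 4**
Reactants: 7
Product: 8 ((2S,3R,4E)-2,3-bis{[(TBS)oxy]methyl}hex-4-enoic acid)
Conditions: LDA, TMSCl, THF, −78 °C to rt; then aq. KHSO4 workup
Reagents that add atoms: none (the silyl ester is hydrolysed on workup)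
Why: Ireland–Claisen [3,3]-sigmatropic rearrangement.
- The (E)-alkene and the (E)-silyl ketene acetal (LDA/THF, no HMPA) react through a chair transition state to give the anti-2,3 product.
- The (S)-carbinol transfers its chirality to C3 (R), and C4 (S) is set relative to C3.
- The carbinol stereocentre is destroyed, leaving an E-propenyl group as the masked C2 carbon.
- The in-situ TMSCl quench avoids β-elimination of the silyloxy group.

**Step 5**
Reactants: 8, 9 (N,O-dimethylhydroxylamine hydrochloride)
Product: 10 (Weinreb amide of 8)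
Conditions: EDC·HCl, HOBt, iPr2NEt, CH2Cl2, 0 °C to rt
Reagents that add atoms: none (9 is a reactant)
Why: Mild carbodiimide coupling avoids acid-chloride and ketene formation, so the α-stereocentre is not epimerised. The minor Claisen diastereomer is removed by chromatography here.

**Step 6**
Reactants: 10, 2 (as its Grignard, prepared in situ with Mg)
Product: 11 (aryl ketone: (2S,3R,E)-2,3-bis(TBSOCH2)-1-Ar-hex-4-en-1-one)
Conditions: ArMgBr (2.5 equiv), THF, 0 °C to rt
Reagents that add atoms: ArMgBr, COc1cc([Mg]Br)cc(OC)c1O[Si](C)(C)C(C)(C)C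
Why: Weinreb ketone synthesis, in which a stable chelated tetrahedral intermediate prevents over-addition.

**Step 7**
Reactants: 11
Product: 12 ((2R,3S)-2,3-bis(TBSOCH2)-4-Ar-4-oxobutanal)
Conditions: O3, CH2Cl2, −78 °C; then Me2S, −78 °C to rt
Reagents that add atoms: ozone, [O-][O+]=O (its oxygen ends up in the aldehyde)
Why: Ozonolysis cleaves the trisubstituted-free propenyl group selectively over the arenes, the silyl ethers and the ketone, giving the C2 aldehyde. It is used crude to avoid epimerisation at C3.

**Step 8**
Reactants: 12, 2 (as ArMgBr)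
Product: 13 (C2 carbinol, 1:1 to 3:1 at C2; (2S,3R) retained)
Conditions: ArMgBr (1.2 equiv), THF, −78 to −20 °C
Reagents that add atoms: ArMgBr, COc1cc([Mg]Br)cc(OC)c1O[Si](C)(C)C(C)(C)C
Why: Nucleophilic 1,2-addition; the aldehyde is far more reactive than the hindered aryl ketone at low temperature. The C2 epimer ratio is irrelevant because C2 is re-set in Step 10.

**Step 9**
Reactants: 13
Product: 14 (tetraol-ketone, all four TBS groups removed)
Conditions: TBAF, AcOH (1:1 buffered), THF, 0 °C to rt
Reagents that add atoms: none
Why: Fluoride desilylation; the AcOH buffer suppresses E1cB loss of the β-oxygen from the β-oxy ketone and enolisation at C4.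

**Step 10**
Reactants: 14
Product: 15 (target)
Conditions: p-TsOH·H2O (0.2 equiv), MeCN, rt to 40 °C
Reagents that add atoms: none (water is lost)
Why: Acid-catalysed cyclodehydration.
- The p-hydroxy-aryl carbinol ionises to a quinone methide or benzylic cation, which the primary C5–OH captures in a 5-exo closure. C9–OH cannot close (it would form an oxetane).
- The ionisation is reversible, so the all-trans THF forms under C3 control.
- C3 and C4 are not touched.

---

**Compound list**

| No. | Name | SMILES | Role |
|---|---|---|---|
| 1 | 4-bromo-2,6-dimethoxyphenol | COc1cc(Br)cc(OC)c1O | starting material |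
| 2 | tert-butyl(4-bromo-2,6-dimethoxyphenoxy)dimethylsilane | COc1cc(Br)cc(OC)c1O[Si](C)(C)C(C)(C)C | intermediate |
| 3 | (S)-but-3-en-2-ol | C[C@H](O)C=C | starting material |
| 4 | allyl TBS ether | C=CCO[Si](C)(C)C(C)(C)C | starting material |
| 5 | (S,E)-5-(TBSO)pent-3-en-2-ol | C[C@H](O)/C=C/CO[Si](C)(C)C(C)(C)C | intermediate |
| 6 | 3-(TBSO)propanoic acid | OC(=O)CCO[Si](C)(C)C(C)(C)C | starting material |
| 7 | allylic ester of 5 and 6 | C[C@H](OC(=O)CCO[Si](C)(C)C(C)(C)C)/C=C/CO[Si](C)(C)C(C)(C)C | intermediate |
| 8 | (2S,3R,4E)-2,3-bis(TBSOCH2)hex-4-enoic acid | O=C(O)[C@H](CO[Si](C)(C)C(C)(C)C)[C@H](CO[Si](C)(C)C(C)(C)C)/C=C/C | intermediate |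
| 9 | N,O-dimethylhydroxylamine·HCl | CNOC.Cl | starting material |
| 10 | Weinreb amide of 8 | CON(C)C(=O)[C@H](CO[Si](C)(C)C(C)(C)C)[C@H](CO[Si](C)(C)C(C)(C)C)/C=C/C | intermediate |
| 11 | aryl ketone (Ar = 4-TBSO-3,5-dimethoxyphenyl) | COc1cc(cc(OC)c1O[Si](C)(C)C(C)(C)C)C(=O)[C@H](CO[Si](C)(C)C(C)(C)C)[C@H](CO[Si](C)(C)C(C)(C)C)/C=C/C | intermediate |
| 12 | aldehyde | COc1cc(cc(OC)c1O[Si](C)(C)C(C)(C)C)C(=O)[C@H](CO[Si](C)(C)C(C)(C)C)[C@H](CO[Si](C)(C)C(C)(C)C)C=O | intermediate |
| 13 | C2 carbinol (epimeric at C2) | COc1cc(cc(OC)c1O[Si](C)(C)C(C)(C)C)C(=O)[C@H](CO[Si](C)(C)C(C)(C)C)[C@H](CO[Si](C)(C)C(C)(C)C)C(O)c2cc(OC)c(O[Si](C)(C)C(C)(C)C)c(OC)c2 | intermediate |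
| 14 | tetraol-ketone (all TBS removed) | COc1cc(cc(OC)c1O)C(=O)[C@H](CO)[C@H](CO)C(O)c2cc(OC)c(O)c(OC)c2 | intermediate |
| 15 | (4-hydroxy-3,5-dimethoxyphenyl)[(3S,4R,5S)-4-(hydroxymethyl)-5-(4-hydroxy-3,5-dimethoxyphenyl)oxolan-3-yl]methanone | COc1cc(C(=O)[C@@H]2CO[C@H](c3cc(OC)c(O)c(OC)c3)[C@H]2CO)cc(OC)c1O | target |

**Total steps:** 10 (Step 1 is a side branch making the aryl bromide).
**Longest linear sequence:** 9 steps (Steps 2 to 10, from 3).

**Three steps most likely to fail**
1. **Step 4 (Ireland–Claisen).**
   - Risk: the β-silyloxy ester enolate may eliminate, or the enolate geometry may erode and give a mixture of C4 epimers.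
   - Fallback: run an Eschenmoser–Claisen of 5 with Me2NC(OMe)2CH3 to set only C3 from the carbinol. Then make the aryl ketone and ozonolyse as before, and install C5 by α-hydroxymethylation of the ketone with monomeric HCHO. C4 is then equilibrated to the trans isomer.
2. **Step 8 (ArMgBr addition to the aldehyde).**
   - Risk: C3 epimerisation of the α-stereogenic aldehyde, or enolisation and β-elimination of the aryl ketone.
   - Fallback: swap the order. Add ArMgBr to the aldehyde-Weinreb amide (the amide tolerates the addition at −78 °C), silylate the resulting C2–OH, and only then form the ketone with a second ArMgBr.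
3. **Step 10 (cyclodehydration).**
   - Risk: poor 2,3-trans selectivity, or competing hemiketal formation or dehydration to the enone.
   - Fallback: close the ring kinetically instead. Use a PMB group on C5 and TBS on C9 so the C5–OH can be freed selectively. Separate the C2 carbinol diastereomers, then do an intramolecular Mitsunobu O-alkylation with retention at C2, using the isolated (S)-carbinol.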